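**Retrosynthetic overview**

1. Target 20 ← acetate of bromohydrin 19 ← cis-reduction of the deconjugated α'-bromo ketone 18 ← C4 bromination of spiro enone 14; the ring A stereocenters C3 and C4 are set last, relayed from the axial C10 chlorine.
2. 14 ← ring B olefin 11 by three consecutive trans-diaxial events (epoxide anti to C1, chloride at C10, chloronium-guided bromide at C9); 11 ← Stork–Danheiser methylation of vinylogous ester 9.
3. 9 ← enol carbonate 7 in one flask: Pd-catalysed decarboxylative asymmetric allylation sets the spiro carbon C6 (bond C6–C11), then ring-closing metathesis closes ring B by joining C9 to C10, the two carbons that later carry Br and Cl.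
4. Enabling feature: C6 is α to C1, which is held at carbonyl level (vinylogous ester) so that C6 can be the enolate carbon; C11 and C10 are then the first two carbons of an allyl unit, and C9/C10, the trans-dihalide carbons of ring B, are an olefin retron.
5. Order of rings: ring A (C1–C6 with the C5 gem-dimethyl group) comes intact from dimedone; ring B is formed by the key step.

Key step: step 5

Remark: atoms keep the numbering of the target core throughout (C1 methylidene carbon, C3 acetoxy carbon, C4 CHBr, C5 CMe2, C6 spiro carbon, C9 C(Me)Br, C10 CHCl; ring A = C1 to C6, ring B = C6 to C11), and the acetyl group is taken to be the O-acetate at C3 as drawn in the SMILES.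

**Step 1**
Reactants: 1 5,5-dimethylcyclohexane-1,3-dione (dimedone)
Product: 2 5,5-dimethyl-3-(2-methylpropoxy)cyclohex-2-en-1-one
Conditions: i-BuOH, TsOH·H2O (cat.), toluene, reflux, Dean–Stark
Reagents that add atoms: 2-methylpropan-1-ol CC(C)CO
Why: Acid-catalysed enol etherification of the cyclic 1,3-dione with azeotropic removal of water gives the vinylogous ester; no stereocenter is formed.

**Step 2**
Reactants: 3 4-bromo-2-methylbut-1-ene
Product: 4 4-iodo-2-methylbut-1-ene
Conditions: NaI, acetone, reflux
Reagents that add atoms: sodium iodide [Na+].[I-]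
Why: Finkelstein halide exchange (SN2), driven by precipitation of NaBr from acetone, provides the more reactive primary iodide; no stereocenter.

**Step 3**
Reactants: 2 5,5-dimethyl-3-(2-methylpropoxy)cyclohex-2-en-1-one; 4 4-iodo-2-methylbut-1-ene
Product: 5 rac-5,5-dimethyl-6-(3-methylbut-3-en-1-yl)-3-(2-methylpropoxy)cyclohex-2-en-1-one
Conditions: LiN(i-Pr)2, THF, −78 °C; then 4, −78 to 23 °C
Reagents that add atoms: none
Why: Kinetic α'-deprotonation of the vinylogous ester (Stork–Danheiser alkylation; C6 is the only α' carbon) and SN2 alkylation by the primary iodide should give 5 as a racemate, whose C6 stereocenter is erased again in step 4.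

**Step 4**
Reactants: 5 rac-5,5-dimethyl-6-(3-methylbut-3-en-1-yl)-3-(2-methylpropoxy)cyclohex-2-en-1-one; 6 allyl chloroformate
Product: 7 prop-2-en-1-yl 3,3-dimethyl-2-(3-methylbut-3-en-1-yl)-5-(2-methylpropoxy)cyclohexa-1,5-dien-1-yl carbonate
Conditions: LiN(i-Pr)2, TMEDA, THF, −78 °C; then 6, −78 °C
Reagents that add atoms: none
Why: A second kinetic deprotonation at C6 gives the tetrasubstituted lithium dienolate, which the hard chloroformate should acylate on oxygen (enol carbonate formation), fixing the C1–C6 enolate regiochemistry for the key step; no stereocenter remains.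

**Step 5**
Reactants: 7 prop-2-en-1-yl 3,3-dimethyl-2-(3-methylbut-3-en-1-yl)-5-(2-methylpropoxy)cyclohexa-1,5-dien-1-yl carbonate
Product: 9 (6S)-5,5,9-trimethyl-3-(2-methylpropoxy)spiro[5.5]undeca-2,9-dien-1-one, via acyclic allyl ketone 8 (not isolated)
Conditions: Pd2(dba)3 (2.5 mol %), (R)-t-BuPHOX (6.25 mol %), toluene, 25 °C; then CuCl (10 mol %), second-generation Grubbs catalyst (5 mol %), 45 °C, same flask
Reagents that add atoms: none
Why: Zerovalent palladium ionizes the allyl carbonate, CO2 is lost and the palladium enolate/π-allyl pair collapses within the chiral phosphinooxazoline pocket to form C6–C11 (decarboxylative asymmetric allylic alkylation), after which the ruthenium alkylidene loads on the monosubstituted allyl olefin and closes ring B on the 1,1-disubstituted olefin, joining C9 to C10 with loss of ethene (ring-closing metathesis). The closest known reaction types are the enantioselective decarboxylative allylation of enol carbonates of α'-substituted vinylogous esters and the metathesis closure of 1,7-dienes to 1-methylcyclohexenes; both are neutral and run in toluene between 25 and 45 °C, so they are combined in one flask, with CuCl removing free phosphine before the ruthenium carbene is added. Ring B is closed in a six-membered diene-to-cycloalkene mode at the C9=C10 bond, the spiro carbon being a spectator. The only new stereocenter, C6, is set by the ligand: by the sense of induction established for 2-alkyl-2-allylcyclohexanones, the (R)-ligand should deliver the allyl group to the enolate face that gives (S)-8. The step needs regiospecific C-allylation without enolate equilibration, which the inner-sphere palladium enolate generated from the fixed enol carbonate secures, and it needs ring B to form in preference to any other pairing, which is secured because the vinylogous-ester olefin is trisubstituted and electron-poor and only one six-membered pairing exists. One operation thus turns an achiral monocycle into the enantioenriched spiro[5.5] core with the C9=C10 olefin in place for both halogens.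

**Step 6**
Reactants: 9 (6S)-5,5,9-trimethyl-3-(2-methylpropoxy)spiro[5.5]undeca-2,9-dien-1-one
Product: 11 (6S)-1,5,5,9-tetramethylspiro[5.5]undeca-1,9-dien-3-one, via tertiary allylic alcohol 10 (not isolated)
Conditions: MeLi, CeCl3, THF, −78 °C; then 10% aq. HCl, 23 °C
Reagents that add atoms: methyllithium [Li]C; water O
Why: The organocerium reagent adds 1,2 to the hindered C1 carbonyl, and acid then hydrolyses the enol ether and eliminates water (Stork–Danheiser transposition), so that C1 carries the future methylidene carbon and C3 the ketone; C6 is untouched.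

**Step 7**
Reactants: 11 (6S)-1,5,5,9-tetramethylspiro[5.5]undeca-1,9-dien-3-one
Product: 12 (6S,9S,10R)-9,10-epoxy-1,5,5,9-tetramethylspiro[5.5]undec-1-en-3-one
Conditions: mCPBA, CH2Cl2, 0 °C
Reagents that add atoms: 3-chloroperoxybenzoic acid O=C(OO)c1cccc(Cl)c1
Why: Prilezhaev epoxidation is chemoselective for the electron-rich trisubstituted ring B olefin over the enone, and because the sp2 carbon C1 is pseudoaxial on the ring B half-chair (the quaternary C5 stays pseudoequatorial) the peracid should come from the face anti to C1, setting C9 and C10.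

**Step 8**
Reactants: 12 (6S,9S,10R)-9,10-epoxy-1,5,5,9-tetramethylspiro[5.5]undec-1-en-3-one
Product: 13 (6S,9S,10S)-10-chloro-9-hydroxy-1,5,5,9-tetramethylspiro[5.5]undec-1-en-3-one
Conditions: LiCl, AcOH, THF, 23 °C
Reagents that add atoms: lithium chloride [Li+].[Cl-]
Why: Halohydrin formation by SN2 opening of the epoxide: chloride should attack the secondary C10 with inversion along the only trans-diaxial (Fürst–Plattner) trajectory of the chair that keeps C5 equatorial, which places Cl on the C1 face and leaves the tertiary C9–O bond intact.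

**Step 9**
Reactants: 13 (6S,9S,10S)-10-chloro-9-hydroxy-1,5,5,9-tetramethylspiro[5.5]undec-1-en-3-one
Product: 14 (6S,9S,10S)-9-bromo-10-chloro-1,5,5,9-tetramethylspiro[5.5]undec-1-en-3-one
Conditions: 48% aq. HBr, CH2Cl2, 0 °C; aq. NaHCO3 work-up
Reagents that add atoms: hydrogen bromide Br
Why: SN1 substitution of the tertiary alcohol by HBr with neighbouring-group participation: the antiperiplanar axial C10 chlorine bridges the C9 cation, so bromide should open the chloronium ion diaxially at the tertiary carbon, on the face the hydroxyl left (net retention at C9, Br trans to Cl), and any HBr adduct of the enone reverts on the bicarbonate work-up.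

**Step 10**
Reactants: 14 (6S,9S,10S)-9-bromo-10-chloro-1,5,5,9-tetramethylspiro[5.5]undec-1-en-3-one
Product: 16 (4R,6R,9S,10S)-4,9-dibromo-10-chloro-1,5,5,9-tetramethylspiro[5.5]undec-1-en-3-one, via trimethylsilyl dienol ether 15 (not isolated)
Conditions: LiN(SiMe3)2, Me3SiCl, THF, −78 °C; then NBS, −78 °C
Reagents that add atoms: N-bromosuccinimide O=C1CCC(=O)N1Br
Why: Kinetic α'-enolization (C4 is the only sp3 α-carbon and −78 °C spares the tertiary bromide) with in situ silylation, then electrophilic bromination of the cross-conjugated silyl dienol ether: the axial C10 chlorine should hold ring A with the C11 methylene pseudoaxial, and NBS then enters C4 axially, anti to the adjacent pseudoaxial C5 methyl and hence cis to C11, which sets C4.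

**Step 11**
Reactants: 16 (4R,6R,9S,10S)-4,9-dibromo-10-chloro-1,5,5,9-tetramethylspiro[5.5]undec-1-en-3-one
Product: 18 (4R,6R,9S,10S)-4,9-dibromo-10-chloro-5,5,9-trimethyl-1-methylidenespiro[5.5]undecan-3-one, via linear silyl dienol ether 17 (not isolated)
Conditions: Me3SiOTf, Et3N, CH2Cl2, −20 °C; then Bu4NF, AcOH, THF, −78 °C
Reagents that add atoms: none
Why: Soft enolization should remove a γ-proton of the C1 methyl group, since the remaining C4–H is equatorial and shielded by CMe2 and Br, and buffered fluoride cleavage of the linear silyl dienol ether protonates kinetically at the α-carbon C2, which moves the olefin out of conjugation into the exocyclic position (deconjugation by α-protonation of a dienolate); C4 is not touched.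

**Step 12**
Reactants: 18 (4R,6R,9S,10S)-4,9-dibromo-10-chloro-5,5,9-trimethyl-1-methylidenespiro[5.5]undecan-3-one
Product: 19 (3S,4R,6R,9S,10S)-4,9-dibromo-10-chloro-5,5,9-trimethyl-1-methylidenespiro[5.5]undecan-3-ol
Conditions: i-Bu2AlH, CH2Cl2, −78 °C
Reagents that add atoms: none
Why: 1,2-Reduction of the α-bromo ketone at −78 °C: hydride should add anti to the axial C4–Br bond (polar Felkin–Anh control), giving the C3 alcohol cis to bromine, while the halides and the exocyclic olefin are inert to i-Bu2AlH at this temperature.

**Step 13**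
Reactants: 19 (3S,4R,6R,9S,10S)-4,9-dibromo-10-chloro-5,5,9-trimethyl-1-methylidenespiro[5.5]undecan-3-ol
Product: 20 (3S,4R,6R,9S,10S)-4,9-dibromo-10-chloro-5,5,9-trimethyl-1-methylidenespiro[5.5]undecan-3-yl acetate
Conditions: Ac2O, pyridine, DMAP (cat.), CH2Cl2, 23 °C
Reagents that add atoms: acetic anhydride CC(=O)OC(C)=O
Why: DMAP-catalysed acylation of the secondary alcohol with acetic anhydride (esterification) completes the target without touching any stereocenter.

**Compound list**

1 | 5,5-dimethylcyclohexane-1,3-dione (dimedone) | CC1(C)CC(=O)CC(=O)C1 | starting material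
2 | 5,5-dimethyl-3-(2-methylpropoxy)cyclohex-2-en-1-one | CC(C)COC1=CC(=O)CC(C)(C)C1 | intermediate
3 | 4-bromo-2-methylbut-1-ene | C=C(C)CCBr | starting material
4 | 4-iodo-2-methylbut-1-ene | C=C(C)CCI | intermediate
5 | rac-5,5-dimethyl-6-(3-methylbut-3-en-1-yl)-3-(2-methylpropoxy)cyclohex-2-en-1-one | O=C1C=C(OCC(C)C)CC(C)(C)C1CCC(C)=C | intermediate
6 | allyl chloroformate (prop-2-en-1-yl carbonochloridate) | C=CCOC(Cl)=O | starting material
7 | prop-2-en-1-yl 3,3-dimethyl-2-(3-methylbut-3-en-1-yl)-5-(2-methylpropoxy)cyclohexa-1,5-dien-1-yl carbonate | C=CCOC(=O)OC1=C(CCC(C)=C)C(C)(C)CC(OCC(C)C)=C1 | intermediate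
8 | (S)-6-allyl-5,5-dimethyl-6-(3-methylbut-3-en-1-yl)-3-(2-methylpropoxy)cyclohex-2-en-1-one | O=C1C=C(OCC(C)C)CC(C)(C)[C@@]1(CC=C)CCC(C)=C | intermediate
9 | (6S)-5,5,9-trimethyl-3-(2-methylpropoxy)spiro[5.5]undeca-2,9-dien-1-one | O=C1C=C(OCC(C)C)CC(C)(C)[C@@]12CCC(C)=CC2 | intermediate
10 | (6S)-1,5,5,9-tetramethyl-3-(2-methylpropoxy)spiro[5.5]undeca-2,9-dien-1-ol (either C1 epimer) | CC1(O)C=C(OCC(C)C)CC(C)(C)[C@@]12CCC(C)=CC2 | intermediate
11 | (6S)-1,5,5,9-tetramethylspiro[5.5]undeca-1,9-dien-3-one | CC1=CC(=O)CC(C)(C)[C@@]12CCC(C)=CC2 | intermediate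
12 | (6S,9S,10R)-9,10-epoxy-1,5,5,9-tetramethylspiro[5.5]undec-1-en-3-one | CC1=CC(=O)CC(C)(C)[C@@]12CC[C@@]3(C)[C@H](O3)C2 | intermediate
13 | (6S,9S,10S)-10-chloro-9-hydroxy-1,5,5,9-tetramethylspiro[5.5]undec-1-en-3-one | CC1=CC(=O)CC(C)(C)[C@@]12CC[C@](C)(O)[C@@H](Cl)C2 | intermediate
14 | (6S,9S,10S)-9-bromo-10-chloro-1,5,5,9-tetramethylspiro[5.5]undec-1-en-3-one | CC1=CC(=O)CC(C)(C)[C@@]12CC[C@](C)(Br)[C@@H](Cl)C2 | intermediate
15 | (6R,9S,10S)-9-bromo-10-chloro-1,5,5,9-tetramethyl-3-(trimethylsilyloxy)spiro[5.5]undeca-1,3-diene | CC1=CC(O[Si](C)(C)C)=CC(C)(C)[C@@]12CC[C@](C)(Br)[C@@H](Cl)C2 | intermediate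
16 | (4R,6R,9S,10S)-4,9-dibromo-10-chloro-1,5,5,9-tetramethylspiro[5.5]undec-1-en-3-one | CC1=CC(=O)[C@H](Br)C(C)(C)[C@@]12CC[C@](C)(Br)[C@@H](Cl)C2 | intermediate
17 | (4R,6R,9S,10S)-4,9-dibromo-10-chloro-5,5,9-trimethyl-1-methylidene-3-(trimethylsilyloxy)spiro[5.5]undec-2-ene | C=C1C=C(O[Si](C)(C)C)[C@H](Br)C(C)(C)[C@@]12CC[C@](C)(Br)[C@@H](Cl)C2 | intermediate
18 | (4R,6R,9S,10S)-4,9-dibromo-10-chloro-5,5,9-trimethyl-1-methylidenespiro[5.5]undecan-3-one | C=C1CC(=O)[C@H](Br)C(C)(C)[C@@]12CC[C@](C)(Br)[C@@H](Cl)C2 | intermediate
19 | (3S,4R,6R,9S,10S)-4,9-dibromo-10-chloro-5,5,9-trimethyl-1-methylidenespiro[5.5]undecan-3-ol | C=C1C[C@H](O)[C@H](Br)C(C)(C)[C@@]12CC[C@](C)(Br)[C@@H](Cl)C2 | intermediate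
20 | (3S,4R,6R,9S,10S)-4,9-dibromo-10-chloro-5,5,9-trimethyl-1-methylidenespiro[5.5]undecan-3-yl acetate | C=C1C[C@H](OC(C)=O)[C@H](Br)C(C)(C)[C@@]12CC[C@](C)(Br)[C@@H](Cl)C2 | target

**Step count and risks**

Total step count: 13. Longest linear sequence: 12 steps (from 1 through steps 1 and 3 to 13; step 2 is a side branch).

The three steps most likely to fail:

Step 9. Ionization of the tertiary carbinol may end in loss of a proton (E1) or in a 1,2-shift of chlorine instead of clean retentive capture by bromide. The fallback avoids the carbinol altogether and reverses the roles of the halogens. It sets out from 11 and treats the ring B olefin with Et4NBrCl2 in CH2Cl2 at −78 °C; the bromonium ion should form on the face anti to C1 and chloride should open it diaxially at C10. It comes back to the route at 14 and makes no compound outside the list (F0).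

Step 10. Facial selectivity in the bromination may be poor, because the relay from ring B to C4 rests only on a conformational bias of ring A. The fallback sets C4 before ring B is halogenated, so that the flat allylic side of the cyclohexene half-chair is the relay element, and it then lets the acid of the last operation equilibrate C4 through the enol (thermodynamic instead of kinetic control). It sets out from 11: LiN(SiMe3)2 and then NBS at −78 °C should give (4R,6R)-4-bromo-1,5,5,9-tetramethylspiro[5.5]undeca-1,9-dien-3-one F1. mCPBA should give the epoxide (4R,6R,9S,10R)-4-bromo-9,10-epoxy-1,5,5,9-tetramethylspiro[5.5]undec-1-en-3-one F2. LiCl and AcOH should give the chlorohydrin (4R,6R,9S,10S)-4-bromo-10-chloro-9-hydroxy-1,5,5,9-tetramethylspiro[5.5]undec-1-en-3-one F3. Aqueous HBr then comes back to the route at 16.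

Step 11. Enolization may occur towards C4 (loss of the C4 configuration), or the β,γ-enone may slip back into conjugation during desilylation. The fallback traps the linear dienol under acid and reduces the deconjugated ketone as it is released, so that it never has to be handled. It sets out from 16: isopropenyl acetate with TsOH (cat.) at 60 °C should give the linear dienyl acetate (4R,6R,9S,10S)-4,9-dibromo-10-chloro-5,5,9-trimethyl-1-methylidenespiro[5.5]undec-2-en-3-yl acetate F4. NaBH4 in EtOH/THF at 0 °C cleaves the enol acetate and reduces the ketone in situ, hydride again adding anti to bromine. It comes back to the route at 19.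

**Further compounds**

F0 | step 9 | none | none
F1 | step 10 | (4R,6R)-4-bromo-1,5,5,9-tetramethylspiro[5.5]undeca-1,9-dien-3-one | CC1=CC(=O)[C@H](Br)C(C)(C)[C@@]12CCC(C)=CC2
F2 | step 10 | (4R,6R,9S,10R)-4-bromo-9,10-epoxy-1,5,5,9-tetramethylspiro[5.5]undec-1-en-3-one | CC1=CC(=O)[C@H](Br)C(C)(C)[C@@]12CC[C@@]3(C)[C@H](O3)C2
F3 | step 10 | (4R,6R,9S,10S)-4-bromo-10-chloro-9-hydroxy-1,5,5,9-tetramethylspiro[5.5]undec-1-en-3-one | CC1=CC(=O)[C@H](Br)C(C)(C)[C@@]12CC[C@](C)(O)[C@@H](Cl)C2
F4 | step 11 | (4R,6R,9S,10S)-4,9-dibromo-10-chloro-5,5,9-trimethyl-1-methylidenespiro[5.5]undec-2-en-3-yl acetate | C=C1C=C(OC(C)=O)[C@H](Br)C(C)(C)[C@@]12CC[C@](C)(Br)[C@@H](Cl)C2
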